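**Retrosynthetic overview** (target numbered as a bicyclo[9.3.1]pentadecane: C1 and C11 are the ring-fusion CH carbons, C15 the quaternary CHO carbon, C12 the spiro carbon)
1. Endgame: CHO from a CH2OTBS group; the C12 oxirane from a C12 ketone by sulfonium methylide transfer.
2. Key disconnection: C15–C1 together with C11–C12, by an intramolecular Diels–Alder reaction of the acyclic, achiral trienal 25. The enabling feature is the cyclohexane ring C1–C15–C11–C12–C13–C14: its quaternary formyl carbon C15 lies between two CH carbons, with CHO cis to C2 and trans to C10, which is the endo adduct of an E-enal (C15=C11) and an E-diene (C1=C14–C13=C12). Because the C2–C10 chain already joins C1 to C11, the C15–C1 bond also closes the 12-membered ring.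
3. The C12 oxygen comes from a silyl group on the diene terminus (Tamao oxidation); the ring alkene is removed through the enone by conjugate reduction.
4. Trienal 25 is assembled from two carbocuprations of propyne (both Z-alkenes), (E)-1,3-dichloropropene plus a Suzuki coupling (silyl diene), and a Wittig reaction (E-enal).
5. Ring order: cyclohexene and 12-membered ring together in step 11; oxirane last, in step 16.

Key step: step 11

Assumption: the (R)-oxazaborolidinium catalyst, binding a 2-substituted enal through boron and the formyl C–H···O contact, is taken to shield the Re face of the α-carbon (C15); the mirror-image catalyst would be used if the sense proved opposite.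

Step 1
Reactants: 1 2-(2-bromoethyl)-1,3-dioxolane; 2 propyne; 3 oxirane
Product: 7 (3Z)-6-(1,3-dioxolan-2-yl)-4-methylhex-3-en-1-ol, via Grignard reagent 4 (not isolated), via alkylcopper 5 (not isolated), via alkenylcopper 6 (not isolated)
Conditions: Mg, THF, 25 °C; CuBr·SMe2, Et2O/Me2S, −45 °C; 2, −25 °C; LiC≡CC3H7, HMPA, then 3, −40 to −10 °C; H2O
Reagents that add atoms: none
Why: Normant carbocupration: the alkylcopper adds syn across propyne with carbon going to the methyl-bearing carbon, and the derived alkynyl cuprate opens oxirane with retention at the alkenyl carbon, so the two chain carbons end up cis (Z); no stereocentre is formed.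

Step 2
Reactants: 7 (3Z)-6-(1,3-dioxolan-2-yl)-4-methylhex-3-en-1-ol
Product: 8 2-[(3Z)-6-bromo-3-methylhex-3-en-1-yl]-1,3-dioxolane
Conditions: CBr4, PPh3, 2,6-lutidine, CH2Cl2, 0 °C
Reagents that add atoms: carbon tetrabromide, BrC(Br)(Br)Br
Why: Appel bromination of a primary alcohol under buffered conditions that should spare the acetal and the alkene geometry.

Step 3
Reactants: 8 2-[(3Z)-6-bromo-3-methylhex-3-en-1-yl]-1,3-dioxolane; 2 propyne; 9 (E)-1,3-dichloroprop-1-ene
Product: 13 2-[(3Z,7Z,10E)-11-chloro-3,7-dimethylundeca-3,7,10-trien-1-yl]-1,3-dioxolane, via Grignard reagent 10 (not isolated), via alkylcopper 11 (not isolated), via alkenylcopper 12 (not isolated)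
Conditions: Mg, THF; CuBr·SMe2, Et2O/Me2S, −45 °C; 2, −25 °C; 9, −30 to 0 °C
Reagents that add atoms: none
Why: A second Normant carbocupration sets the other Z-alkene in the same way, and the alkenylcopper should displace the allylic chloride of 9 at its CH2 terminus (SN2), leaving the E-vinyl chloride as the handle for the diene.

Step 4
Reactants: 13 2-[(3Z,7Z,10E)-11-chloro-3,7-dimethylundeca-3,7,10-trien-1-yl]-1,3-dioxolane
Product: 14 (4Z,8Z,11E)-12-chloro-4,8-dimethyldodeca-4,8,11-trienal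
Conditions: PPTS, acetone/H2O, 60 °C
Reagents that add atoms: water, O
Why: Mild acid-catalysed hydrolysis of the dioxolane, run at a stage where only isolated alkenes and a vinyl chloride are present.

Step 5
Reactants: 15 ethyl (triphenyl-λ5-phosphanylidene)acetate; 16 5-bromo-2-methylpent-2-ene
Product: 18 ethyl 6-methyl-2-(triphenyl-λ5-phosphanylidene)hept-5-enoate, via phosphonium bromide 17 (not isolated)
Conditions: NaI (cat.), MeCN, reflux; then aq NaOH, CH2Cl2
Reagents that add atoms: none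
Why: C-alkylation of a stabilized phosphorus ylide by a primary halide, followed by deprotonation of the phosphonium salt, should give the α-branched stabilized ylide.

Step 6
Reactants: 14 (4Z,8Z,11E)-12-chloro-4,8-dimethyldodeca-4,8,11-trienal; 18 ethyl 6-methyl-2-(triphenyl-λ5-phosphanylidene)hept-5-enoate
Product: 19 ethyl (2E,6Z,10Z,13E)-14-chloro-6,10-dimethyl-2-(4-methylpent-3-en-1-yl)tetradeca-2,6,10,13-tetraenoate
Conditions: toluene, 90 °C
Reagents that add atoms: none
Why: Wittig olefination with an α-branched ester-stabilized ylide should be E-selective, placing the ester trans and the methylpentenyl chain cis to the main chain.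

Step 7
Reactants: 19 ethyl (2E,6Z,10Z,13E)-14-chloro-6,10-dimethyl-2-(4-methylpent-3-en-1-yl)tetradeca-2,6,10,13-tetraenoate
Product: 20 (2E,6Z,10Z,13E)-14-chloro-6,10-dimethyl-2-(4-methylpent-3-en-1-yl)tetradeca-2,6,10,13-tetraen-1-ol
Conditions: i-Bu2AlH, CH2Cl2, −78 °C; aq potassium sodium tartrate
Reagents that add atoms: none
Why: 1,2-Reduction of an enoate by i-Bu2AlH to the allylic alcohol, with the vinyl chloride and alkene geometries untouched.

Step 8
Reactants: 21 2-ethynyl-4,4,5,5-tetramethyl-1,3,2-dioxaborolane; 22 1,1,1,3,5,5,5-heptamethyltrisiloxane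
Product: 23 1,1,1,3,5,5,5-heptamethyl-3-[(E)-2-(4,4,5,5-tetramethyl-1,3,2-dioxaborolan-2-yl)ethenyl]trisiloxane
Conditions: Pt2[(CH2=CHSiMe2)2O]3 (0.5 mol%), P(t-Bu)3, THF, 25 °C
Reagents that add atoms: none
Why: Hydrosilylation of a terminal alkyne catalysed by zerovalent platinum adds Si–H syn with silicon at the terminal carbon, giving the E-alkene that carries a boron for coupling and an oxidizable silicon.

Step 9
Reactants: 20 (2E,6Z,10Z,13E)-14-chloro-6,10-dimethyl-2-(4-methylpent-3-en-1-yl)tetradeca-2,6,10,13-tetraen-1-ol; 23 1,1,1,3,5,5,5-heptamethyl-3-[(E)-2-(4,4,5,5-tetramethyl-1,3,2-dioxaborolan-2-yl)ethenyl]trisiloxane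
Product: 24 (2E,6Z,10Z,13E,15E)-16-(1,1,1,3,5,5,5-heptamethyltrisiloxan-3-yl)-6,10-dimethyl-2-(4-methylpent-3-en-1-yl)hexadeca-2,6,10,13,15-pentaen-1-ol
Conditions: Pd(OAc)2 (5 mol%), SPhos, K3PO4, THF/H2O, 50 °C
Reagents that add atoms: none
Why: Suzuki–Miyaura coupling of an alkenyl chloride with an alkenylboronate proceeds with retention at both sp2 carbons, and boron should couple in preference to the siloxane silicon, giving the (13E,15E)-silyl diene.

Step 10
Reactants: 24 (2E,6Z,10Z,13E,15E)-16-(1,1,1,3,5,5,5-heptamethyltrisiloxan-3-yl)-6,10-dimethyl-2-(4-methylpent-3-en-1-yl)hexadeca-2,6,10,13,15-pentaen-1-ol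
Product: 25 (2E,6Z,10Z,13E,15E)-16-(1,1,1,3,5,5,5-heptamethyltrisiloxan-3-yl)-6,10-dimethyl-2-(4-methylpent-3-en-1-yl)hexadeca-2,6,10,13,15-pentaenal
Conditions: MnO2, CH2Cl2, 25 °C
Reagents that add atoms: none
Why: MnO2 oxidation of the single allylic alcohol gives the E-enal without touching the dienylsilane or the skipped alkenes.

Step 11
Reactants: 25 (2E,6Z,10Z,13E,15E)-16-(1,1,1,3,5,5,5-heptamethyltrisiloxan-3-yl)-6,10-dimethyl-2-(4-methylpent-3-en-1-yl)hexadeca-2,6,10,13,15-pentaenal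
Product: 27 [(1S,3Z,7Z,11R,12R,15S)-12-(1,1,1,3,5,5,5-heptamethyltrisiloxan-3-yl)-4,8-dimethyl-15-(4-methylpent-3-en-1-yl)bicyclo[9.3.1]pentadeca-3,7,13-trien-15-yl]methanol, via Diels–Alder adduct aldehyde 26 (not isolated)
Conditions: (R)-3,3-diphenyl-1-(o-tolyl)tetrahydro-1H,3H-pyrrolo[1,2-c][1,3,2]oxazaborole·Tf2NH (25 mol%), CH2Cl2, −40 to −20 °C, 25 added over 12 h (2 mM final); then MeOH, NaBH4, −20 to 0 °C
Reagents that add atoms: none
Why: The boron cation binds the formyl group of 25, and the s-trans enal (C15=C11) undergoes a concerted, asynchronous normal-demand [4+2] cycloaddition with the (13E,15E)-diene; the closest known reaction type is the catalytic enantioselective Diels–Alder macrobicyclization of acyclic trienals with cationic oxazaborolidines. The cyclohexene ring (C1, C15, C11, C12, C13, C14) closes by the cycloaddition itself, and the 12-membered ring (C1 to C11 plus C15) closes through the new C15–C1 bond in the bridged 1,3-mode of an intramolecular Diels–Alder reaction, because the C2–C10 tether joins the diene terminus C1 to the β-carbon C11 of the dienophile. Suprafacial addition to the E-enal fixes CHO trans to C10, the endo orientation of the catalyst-bound formyl group places CHO cis to C2 and to the silyl group at C12, and the catalyst shields the Re face of C15 so that C1 adds to the Si face, giving 15S and hence 1S and 11R. The regiochemistry needed (C1 to C15, not C1 to C11) should follow from the preference of the alkyl-bearing diene terminus for the α-carbon of the enal, the silyl group at the other terminus having almost no directing power. Cyclization must outrun oligomerization, which slow addition to the catalyst at millimolar concentration should secure, and aldehyde 26 is reduced in the same flask so that the Lewis acid cannot trigger a carbonyl-ene reaction between the formyl group and the side-chain alkene.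

Step 12
Reactants: 27 [(1S,3Z,7Z,11R,12R,15S)-12-(1,1,1,3,5,5,5-heptamethyltrisiloxan-3-yl)-4,8-dimethyl-15-(4-methylpent-3-en-1-yl)bicyclo[9.3.1]pentadeca-3,7,13-trien-15-yl]methanol
Product: 28 tert-butyl{[(1S,3Z,7Z,11R,12R,15S)-12-(1,1,1,3,5,5,5-heptamethyltrisiloxan-3-yl)-4,8-dimethyl-15-(4-methylpent-3-en-1-yl)bicyclo[9.3.1]pentadeca-3,7,13-trien-15-yl]methoxy}dimethylsilane
Conditions: TBSCl, imidazole, DMF, 25 °C
Reagents that add atoms: tert-butyl(chloro)dimethylsilane, CC(C)(C)[Si](C)(C)Cl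
Why: Silylation of the primary neopentyl alcohol masks the future aldehyde for the ylide step, and is done at once so that the alcohol does not exchange onto the neighbouring siloxane.

Step 13
Reactants: 28 tert-butyl{[(1S,3Z,7Z,11R,12R,15S)-12-(1,1,1,3,5,5,5-heptamethyltrisiloxan-3-yl)-4,8-dimethyl-15-(4-methylpent-3-en-1-yl)bicyclo[9.3.1]pentadeca-3,7,13-trien-15-yl]methoxy}dimethylsilane
Product: 29 (1S,3Z,7Z,11R,12R,15S)-15-{[tert-butyl(dimethyl)silyl]oxymethyl}-4,8-dimethyl-15-(4-methylpent-3-en-1-yl)bicyclo[9.3.1]pentadeca-3,7,13-trien-12-ol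
Conditions: KF, KHCO3, 30% H2O2, THF/MeOH, 40 °C
Reagents that add atoms: hydrogen peroxide, OO
Why: Tamao oxidation: fluoride and peroxide activate the siloxane silicon and the allyl carbon migrates from silicon to oxygen with retention at C12 and without allylic shift; this stereocentre is erased in the next step.

Step 14
Reactants: 29 (1S,3Z,7Z,11R,12R,15S)-15-{[tert-butyl(dimethyl)silyl]oxymethyl}-4,8-dimethyl-15-(4-methylpent-3-en-1-yl)bicyclo[9.3.1]pentadeca-3,7,13-trien-12-ol
Product: 30 (1S,3Z,7Z,11R,15S)-15-{[tert-butyl(dimethyl)silyl]oxymethyl}-4,8-dimethyl-15-(4-methylpent-3-en-1-yl)bicyclo[9.3.1]pentadeca-3,7,13-trien-12-one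
Conditions: Dess–Martin periodinane, NaHCO3, CH2Cl2, 0 to 25 °C
Reagents that add atoms: none
Why: Dess–Martin oxidation of the allylic alcohol gives the enone under neutral conditions that should leave C11, which is α to the new carbonyl, unepimerized.

Step 15
Reactants: 30 (1S,3Z,7Z,11R,15S)-15-{[tert-butyl(dimethyl)silyl]oxymethyl}-4,8-dimethyl-15-(4-methylpent-3-en-1-yl)bicyclo[9.3.1]pentadeca-3,7,13-trien-12-one
Product: 31 (1R,3Z,7Z,11R,15S)-15-{[tert-butyl(dimethyl)silyl]oxymethyl}-4,8-dimethyl-15-(4-methylpent-3-en-1-yl)bicyclo[9.3.1]pentadeca-3,7-dien-12-one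
Conditions: [(Ph3P)CuH]6, H2O, toluene, 25 °C
Reagents that add atoms: none
Why: Conjugate reduction with Stryker's reagent delivers hydride to C14 of the enone only, so the isolated trisubstituted alkenes, the silyl ether and the C11 stereocentre (no base present) should be untouched; the C1 descriptor changes only through priority rules.

Step 16
Reactants: 31 (1R,3Z,7Z,11R,15S)-15-{[tert-butyl(dimethyl)silyl]oxymethyl}-4,8-dimethyl-15-(4-methylpent-3-en-1-yl)bicyclo[9.3.1]pentadeca-3,7-dien-12-one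
Product: 32 tert-butyl{[(1R,3Z,7Z,11R,12S,15S)-4,8-dimethyl-15-(4-methylpent-3-en-1-yl)spiro[bicyclo[9.3.1]pentadeca-3,7-diene-12,2'-oxiran]-15-yl]methoxy}dimethylsilane
Conditions: Me3S+ I−, KN(SiMe3)2, THF, −10 to 0 °C
Reagents that add atoms: trimethylsulfonium iodide, C[S+](C)C.[I-]
Why: Corey–Chaykovsky epoxidation: the small, irreversibly adding sulfonium ylide should attack C12 from the face anti to the C10 branch on the neighbouring C11 (syn to H-11), the other face being blocked by the axial C15 side chain, which places the new CH2 cis to the C15 oxymethyl group and the oxygen trans (12S).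

Step 17
Reactants: 32 tert-butyl{[(1R,3Z,7Z,11R,12S,15S)-4,8-dimethyl-15-(4-methylpent-3-en-1-yl)spiro[bicyclo[9.3.1]pentadeca-3,7-diene-12,2'-oxiran]-15-yl]methoxy}dimethylsilane
Product: 33 [(1R,3Z,7Z,11R,12S,15S)-4,8-dimethyl-15-(4-methylpent-3-en-1-yl)spiro[bicyclo[9.3.1]pentadeca-3,7-diene-12,2'-oxiran]-15-yl]methanol
Conditions: Bu4NF, AcOH, THF, 25 to 40 °C
Reagents that add atoms: none
Why: Fluoride desilylation buffered with acetic acid, so that no free alkoxide is present to open the nearby oxirane.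

Step 18
Reactants: 33 [(1R,3Z,7Z,11R,12S,15S)-4,8-dimethyl-15-(4-methylpent-3-en-1-yl)spiro[bicyclo[9.3.1]pentadeca-3,7-diene-12,2'-oxiran]-15-yl]methanol
Product: 34 (1R,3Z,7Z,11R,12S,15S)-4,8-dimethyl-15-(4-methylpent-3-en-1-yl)spiro[bicyclo[9.3.1]pentadeca-3,7-diene-12,2'-oxirane]-15-carbaldehyde
Conditions: Dess–Martin periodinane, NaHCO3, CH2Cl2, 0 °C
Reagents that add atoms: none
Why: Buffered Dess–Martin oxidation of the neopentyl alcohol to the non-enolizable aldehyde should tolerate the oxirane and the three trisubstituted alkenes.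

**Compound list**
1 | 2-(2-bromoethyl)-1,3-dioxolane | BrCCC1OCCO1 | starting material
2 | propyne | CC#C | starting material
3 | oxirane | C1CO1 | starting material
4 | [2-(1,3-dioxolan-2-yl)ethyl]magnesium bromide | Br[Mg]CCC1OCCO1 | intermediate
5 | [2-(1,3-dioxolan-2-yl)ethyl]copper (magnesium dibromide complex) | [Cu]CCC1OCCO1 | intermediate
6 | [(1Z)-4-(1,3-dioxolan-2-yl)-2-methylbut-1-en-1-yl]copper | [Cu]/C=C(/C)CCC1OCCO1 | intermediate
7 | (3Z)-6-(1,3-dioxolan-2-yl)-4-methylhex-3-en-1-ol | OCC/C=C(/C)CCC1OCCO1 | intermediate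
8 | 2-[(3Z)-6-bromo-3-methylhex-3-en-1-yl]-1,3-dioxolane | BrCC/C=C(/C)CCC1OCCO1 | intermediate
9 | (E)-1,3-dichloroprop-1-ene | Cl/C=C/CCl | starting material
10 | [(3Z)-6-(1,3-dioxolan-2-yl)-4-methylhex-3-en-1-yl]magnesium bromide | Br[Mg]CC/C=C(/C)CCC1OCCO1 | intermediate
11 | [(3Z)-6-(1,3-dioxolan-2-yl)-4-methylhex-3-en-1-yl]copper (magnesium dibromide complex) | [Cu]CC/C=C(/C)CCC1OCCO1 | intermediate
12 | [(1Z,5Z)-8-(1,3-dioxolan-2-yl)-2,6-dimethylocta-1,5-dien-1-yl]copper | [Cu]/C=C(/C)CC/C=C(/C)CCC1OCCO1 | intermediate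
13 | 2-[(3Z,7Z,10E)-11-chloro-3,7-dimethylundeca-3,7,10-trien-1-yl]-1,3-dioxolane | Cl/C=C/C/C=C(/C)CC/C=C(/C)CCC1OCCO1 | intermediate
14 | (4Z,8Z,11E)-12-chloro-4,8-dimethyldodeca-4,8,11-trienal | O=CCC/C(C)=C\CC/C(C)=C\C/C=C/Cl | intermediate
15 | ethyl (triphenyl-λ5-phosphanylidene)acetate | CCOC(=O)C=P(c1ccccc1)(c1ccccc1)c1ccccc1 | starting material
16 | 5-bromo-2-methylpent-2-ene | CC(C)=CCCBr | starting material
17 | (1-ethoxy-6-methyl-1-oxohept-5-en-2-yl)triphenylphosphonium bromide | CCOC(=O)C(CCC=C(C)C)[P+](c1ccccc1)(c1ccccc1)c1ccccc1.[Br-] | intermediate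
18 | ethyl 6-methyl-2-(triphenyl-λ5-phosphanylidene)hept-5-enoate | CCOC(=O)C(CCC=C(C)C)=P(c1ccccc1)(c1ccccc1)c1ccccc1 | intermediate
19 | ethyl (2E,6Z,10Z,13E)-14-chloro-6,10-dimethyl-2-(4-methylpent-3-en-1-yl)tetradeca-2,6,10,13-tetraenoate | CCOC(=O)/C(CCC=C(C)C)=C/CC/C(C)=C\CC/C(C)=C\C/C=C/Cl | intermediate
20 | (2E,6Z,10Z,13E)-14-chloro-6,10-dimethyl-2-(4-methylpent-3-en-1-yl)tetradeca-2,6,10,13-tetraen-1-ol | OC/C(CCC=C(C)C)=C/CC/C(C)=C\CC/C(C)=C\C/C=C/Cl | intermediate
21 | 2-ethynyl-4,4,5,5-tetramethyl-1,3,2-dioxaborolane | C#CB1OC(C)(C)C(C)(C)O1 | starting material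
22 | 1,1,1,3,5,5,5-heptamethyltrisiloxane | C[SiH](O[Si](C)(C)C)O[Si](C)(C)C | starting material
23 | 1,1,1,3,5,5,5-heptamethyl-3-[(E)-2-(4,4,5,5-tetramethyl-1,3,2-dioxaborolan-2-yl)ethenyl]trisiloxane | CC1(C)OB(/C=C/[Si](C)(O[Si](C)(C)C)O[Si](C)(C)C)OC1(C)C | intermediate
24 | (2E,6Z,10Z,13E,15E)-16-(1,1,1,3,5,5,5-heptamethyltrisiloxan-3-yl)-6,10-dimethyl-2-(4-methylpent-3-en-1-yl)hexadeca-2,6,10,13,15-pentaen-1-ol | OC/C(CCC=C(C)C)=C/CC/C(C)=C\CC/C(C)=C\C/C=C/C=C/[Si](C)(O[Si](C)(C)C)O[Si](C)(C)C | intermediate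
25 | (2E,6Z,10Z,13E,15E)-16-(1,1,1,3,5,5,5-heptamethyltrisiloxan-3-yl)-6,10-dimethyl-2-(4-methylpent-3-en-1-yl)hexadeca-2,6,10,13,15-pentaenal | O=C/C(CCC=C(C)C)=C/CC/C(C)=C\CC/C(C)=C\C/C=C/C=C/[Si](C)(O[Si](C)(C)C)O[Si](C)(C)C | intermediate
26 | (1S,3Z,7Z,11R,12R,15S)-12-(1,1,1,3,5,5,5-heptamethyltrisiloxan-3-yl)-4,8-dimethyl-15-(4-methylpent-3-en-1-yl)bicyclo[9.3.1]pentadeca-3,7,13-triene-15-carbaldehyde | CC(C)=CCC[C@]1(C=O)[C@H]2C/C=C(/C)CC/C=C(/C)CC[C@H]1[C@H]([Si](C)(O[Si](C)(C)C)O[Si](C)(C)C)C=C2 | intermediate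
27 | [(1S,3Z,7Z,11R,12R,15S)-12-(1,1,1,3,5,5,5-heptamethyltrisiloxan-3-yl)-4,8-dimethyl-15-(4-methylpent-3-en-1-yl)bicyclo[9.3.1]pentadeca-3,7,13-trien-15-yl]methanol | CC(C)=CCC[C@]1(CO)[C@H]2C/C=C(/C)CC/C=C(/C)CC[C@H]1[C@H]([Si](C)(O[Si](C)(C)C)O[Si](C)(C)C)C=C2 | intermediate
28 | tert-butyl{[(1S,3Z,7Z,11R,12R,15S)-12-(1,1,1,3,5,5,5-heptamethyltrisiloxan-3-yl)-4,8-dimethyl-15-(4-methylpent-3-en-1-yl)bicyclo[9.3.1]pentadeca-3,7,13-trien-15-yl]methoxy}dimethylsilane | CC(C)=CCC[C@]1(CO[Si](C)(C)C(C)(C)C)[C@H]2C/C=C(/C)CC/C=C(/C)CC[C@H]1[C@H]([Si](C)(O[Si](C)(C)C)O[Si](C)(C)C)C=C2 | intermediate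
29 | (1S,3Z,7Z,11R,12R,15S)-15-{[tert-butyl(dimethyl)silyl]oxymethyl}-4,8-dimethyl-15-(4-methylpent-3-en-1-yl)bicyclo[9.3.1]pentadeca-3,7,13-trien-12-ol | CC(C)=CCC[C@]1(CO[Si](C)(C)C(C)(C)C)[C@H]2C/C=C(/C)CC/C=C(/C)CC[C@H]1[C@H](O)C=C2 | intermediate
30 | (1S,3Z,7Z,11R,15S)-15-{[tert-butyl(dimethyl)silyl]oxymethyl}-4,8-dimethyl-15-(4-methylpent-3-en-1-yl)bicyclo[9.3.1]pentadeca-3,7,13-trien-12-one | CC(C)=CCC[C@]1(CO[Si](C)(C)C(C)(C)C)[C@H]2C/C=C(/C)CC/C=C(/C)CC[C@H]1C(=O)C=C2 | intermediate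
31 | (1R,3Z,7Z,11R,15S)-15-{[tert-butyl(dimethyl)silyl]oxymethyl}-4,8-dimethyl-15-(4-methylpent-3-en-1-yl)bicyclo[9.3.1]pentadeca-3,7-dien-12-one | CC(C)=CCC[C@]1(CO[Si](C)(C)C(C)(C)C)[C@H]2C/C=C(/C)CC/C=C(/C)CC[C@H]1C(=O)CC2 | intermediate
32 | tert-butyl{[(1R,3Z,7Z,11R,12S,15S)-4,8-dimethyl-15-(4-methylpent-3-en-1-yl)spiro[bicyclo[9.3.1]pentadeca-3,7-diene-12,2'-oxiran]-15-yl]methoxy}dimethylsilane | CC(C)=CCC[C@]1(CO[Si](C)(C)C(C)(C)C)[C@H]2C/C=C(/C)CC/C=C(/C)CC[C@H]1[C@@]1(CC2)CO1 | intermediate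
33 | [(1R,3Z,7Z,11R,12S,15S)-4,8-dimethyl-15-(4-methylpent-3-en-1-yl)spiro[bicyclo[9.3.1]pentadeca-3,7-diene-12,2'-oxiran]-15-yl]methanol | CC(C)=CCC[C@]1(CO)[C@H]2C/C=C(/C)CC/C=C(/C)CC[C@H]1[C@@]1(CC2)CO1 | intermediate
34 | (1R,3Z,7Z,11R,12S,15S)-4,8-dimethyl-15-(4-methylpent-3-en-1-yl)spiro[bicyclo[9.3.1]pentadeca-3,7-diene-12,2'-oxirane]-15-carbaldehyde | CC(C)=CCC[C@]1(C=O)[C@H]2C/C=C(/C)CC/C=C(/C)CC[C@H]1[C@@]1(CC2)CO1 | target

**Step count and risks**
Total step count: 18. Longest linear sequence: 16 steps (steps 1–4, 6, 7, 9–18); steps 5 and 8 prepare reagents 18 and 23 in parallel.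

Steps most likely to fail:

Step 11. The macrocyclic cycloaddition may be too slow at the dilution it needs, so that oligomerization or the fused regiochemical mode (C1 bonding to C11) takes over, or the catalyst may give poor facial or endo selectivity. The fallback sets out from 25 and changes both the activation and the source of asymmetry. Acetalization with anti-pentane-2,4-diol in the enantiomer that leads to the 15S series (PPTS, benzene, water removed) would give the trans-4,6-dimethyl-1,3-dioxane acetal of the enal F1. Me3SiOTf with a hindered pyridine base in CH2Cl2 at −78 °C would ionize it to a vinyl oxocarbenium ion, a far more reactive dienophile, whose ionic intramolecular Diels–Alder reaction under auxiliary control should give the bicyclic dioxane acetal F2. Mild acid hydrolysis (aq oxalic acid on silica) would release the diol and return aldehyde 26, which is reduced to 27 as in step 11. One calibration run would settle the choice of diol.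

Step 16. Methylene transfer may occur on the wrong face of the C12 carbonyl, or the basic ylide may enolize the ketone and epimerize C11. The fallback sets out from enone 30, before the conjugate reduction, where the ring is a flatter half-chair with a different facial bias. The same sulfonium ylide should add 1,2 to the enone carbonyl to give the vinyl oxirane tert-butyl{[(1S,3Z,7Z,11R,12S,15S)-4,8-dimethyl-15-(4-methylpent-3-en-1-yl)spiro[bicyclo[9.3.1]pentadeca-3,7,13-triene-12,2'-oxiran]-15-yl]methoxy}dimethylsilane F3. Diimide (2-nitrobenzenesulfonohydrazide, Et3N, CH2Cl2) should then saturate only the cis-disubstituted ring alkene, and the sequence comes back to the route at 32.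

Step 13. Fluoride may cleave the allylic C–Si bond by protodesilylation with double-bond shift instead of oxidation, or oxidation at the hindered C12 may stall. The fallback sets out from 28 and removes the allylic character first. Diimide reduction of the C13=C14 alkene would give the saturated silane tert-butyl{[(1R,3Z,7Z,11R,12R,15S)-12-(1,1,1,3,5,5,5-heptamethyltrisiloxan-3-yl)-4,8-dimethyl-15-(4-methylpent-3-en-1-yl)bicyclo[9.3.1]pentadeca-3,7-dien-15-yl]methoxy}dimethylsilane F4. Tamao oxidation of this non-allylic silane would give (1R,3Z,7Z,11R,12R,15S)-15-{[tert-butyl(dimethyl)silyl]oxymethyl}-4,8-dimethyl-15-(4-methylpent-3-en-1-yl)bicyclo[9.3.1]pentadeca-3,7-dien-12-ol F5. Dess–Martin oxidation then comes back to the route at 31, bypassing 29 and 30.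

Further compounds
F1 | step 11 | trans-4,6-dimethyl-1,3-dioxane acetal of enal 25 (one enantiomer; the SMILES of F1 and F2 omit the stereocentres of the diol auxiliary) | CC(C)=CCC/C(C1OC(C)CC(C)O1)=C\CC/C(C)=C\CC/C(C)=C\C/C=C/C=C/[Si](C)(O[Si](C)(C)C)O[Si](C)(C)C
F2 | step 11 | trans-4,6-dimethyl-1,3-dioxane acetal of aldehyde 26 | CC(C)=CCC[C@]1(C2OC(C)CC(C)O2)[C@H]3C/C=C(/C)CC/C=C(/C)CC[C@H]1[C@H]([Si](C)(O[Si](C)(C)C)O[Si](C)(C)C)C=C3
F3 | step 16 | tert-butyl{[(1S,3Z,7Z,11R,12S,15S)-4,8-dimethyl-15-(4-methylpent-3-en-1-yl)spiro[bicyclo[9.3.1]pentadeca-3,7,13-triene-12,2'-oxiran]-15-yl]methoxy}dimethylsilane | CC(C)=CCC[C@]1(CO[Si](C)(C)C(C)(C)C)[C@H]2C/C=C(/C)CC/C=C(/C)CC[C@H]1[C@@]1(C=C2)CO1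
F4 | step 13 | tert-butyl{[(1R,3Z,7Z,11R,12R,15S)-12-(1,1,1,3,5,5,5-heptamethyltrisiloxan-3-yl)-4,8-dimethyl-15-(4-methylpent-3-en-1-yl)bicyclo[9.3.1]pentadeca-3,7-dien-15-yl]methoxy}dimethylsilane | CC(C)=CCC[C@]1(CO[Si](C)(C)C(C)(C)C)[C@H]2C/C=C(/C)CC/C=C(/C)CC[C@H]1[C@H]([Si](C)(O[Si](C)(C)C)O[Si](C)(C)C)CC2
F5 | step 13 | (1R,3Z,7Z,11R,12R,15S)-15-{[tert-butyl(dimethyl)silyl]oxymethyl}-4,8-dimethyl-15-(4-methylpent-3-en-1-yl)bicyclo[9.3.1]pentadeca-3,7-dien-12-ol | CC(C)=CCC[C@]1(CO[Si](C)(C)C(C)(C)C)[C@H]2C/C=C(/C)CC/C=C(/C)CC[C@H]1[C@H](O)CC2
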